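**Remark on the chemistry:** the target has no stereogenic element, so no stereochemical assumption is needed. Compounds 1, 4, 7 and 8 are taken as purchased materials.

**Atom labels.** Ring A carbons are C1A to C6A: C1A bears the depside carbonyl, C2A methyl, C3A hydrogen, C4A methoxy, C5A the carboxyl, C6A hydroxyl. Ring B carbons are C1B to C6B: C1B bears the methyl ester, C2B methyl, C3B hydrogen, C4B the depside oxygen, C5B methyl, C6B hydroxyl.

**Compound numbers used throughout.**
- 1: 3,5-dimethoxytoluene
- 2: 2,6-dimethoxy-4-methylphenyllithium
- 3: 2,6-dimethoxy-4-methylbenzoic acid
- 4: benzyl bromide
- 5: benzyl 2,6-dimethoxy-4-methylbenzoate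
- 6: benzyl 3-iodo-2,6-dimethoxy-4-methylbenzoate
- 7: carbon monoxide
- 8: methyl atrarate
- 9: the coupled depside with both ring A oxygens methylated and the C5A carboxyl as benzyl ester
- 10: its C6A phenol
- 11: the target

## Analysis of the target

Compound 11 is a depside: two pentasubstituted benzene rings, ring A and ring B, joined by a single aryl ester, with no stereocentre, axis or double-bond geometry to control. The sensitive groups are three. The aryl ester is an acyl donor towards bases and nucleophiles. The electron-rich salicylic acid at C5A and C6A can lose CO2 on heating or in strong acid. The methyl ester on C1B must survive the unmasking of the acid. Three carboxyl-level carbons must end in three different states (free acid on C5A, aryl ester on C1A, methyl ester on C1B), and the two oxygens of ring A must be told apart (methyl ether on C4A, free hydroxyl on C6A). The hardest bond is the ester itself: its carbonyl sits on C1A between the C2A methyl and the C6A oxygen, and its oxygen sits on C4B next to the C5B methyl, with a second hydroxyl on C6B in the same ring. The strategy rests on that one-carbon unit between C1A and the oxygen on C4B, which can be brought in as carbon monoxide between an aryl-palladium bond and a phenol. Ring A without that carbon is a 2,6-dioxygenated 4-methylbenzoate with a mirror plane through C5A and C2A, so it can be made from a symmetric arene and functionalised at either of two equivalent positions.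

## Retrosynthetic reasoning

**11 to 10.** The free carboxyl on C5A is traced back to a benzyl ester, cutting the O-benzyl bond. A benzyl ester is chosen because hydrogenolysis is neutral and leaves the depside linkage, the C1B methyl ester and the C4A methyl ether alone. The acid is released last so that the decarboxylation-prone salicylic acid sees no further chemistry.

**10 to 9.** The hydroxyl on C6A is traced back to a methyl ether, cutting the O-methyl bond. This makes the two ring A oxygens identical in the precursors, which is what allows a symmetric ring A building block. The forward step must cleave only the ether on C6A. That ether is the only one flanked by two carbonyl groups (the depside carbonyl on C1A and the benzyl ester on C5A), and a chelating boron Lewis acid can use this difference.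

**9 to 6, 7 and 8.** Both bonds of the depside carbonyl are cut: C1A to carbonyl and carbonyl to the oxygen on C4B. Cutting here, and not only at the C-O bond, avoids making and activating a di-ortho-substituted benzoic acid. The carbonyl carbon becomes compound 7, ring A becomes aryl iodide 6 and ring B becomes phenol 8, which can be bought. The forward reaction is a palladium-catalysed three-component carbonylation that must acylate the hydroxyl on C4B and not the one on C6B, and must insert 7 before any direct aryl-oxygen coupling.

**6 to 5.** The C-I bond is cut. In 5 the two free ring positions are related by the mirror plane, and each is ortho to one methoxy group, para to the other and ortho to the methyl group. Electrophilic iodination can therefore give only one mono-iodide, and the regiochemistry of C1A is settled by symmetry.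

**5 to 3 and 4.** The benzyl-oxygen bond of the ester is cut. The forward reaction is alkylation of the carboxylate of 3 by 4, which takes place at the benzylic carbon and is therefore not slowed by the two ortho methoxy groups that would slow acyl-transfer esterification.

**3 to 1 (through 2).** The bond between the ring and the carboxyl carbon is cut. The ring hydrogen of 1 that lies between the two methoxy groups is the most acidic one and is flanked by two coordinating oxygens, so directed lithiation to 2 followed by carboxylation places the future C5A carboxyl on the symmetry axis.

## Alternatives that were turned down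

**Alternative 1:** Danheiser-type benzannulation.
- Disconnection: ring A is taken apart completely by cutting C2A-C3A, C6A-C5A, C4A-C3A and C6A-C1A. Ring B is left carrying an open-chain diazo ketone ester A2, with a separate methoxyalkyne A3.
- Forward key step: irradiation of A2 causes a Wolff rearrangement (C2A-C3A) to a vinylketene function, which adds A3 in a (2+2) sense (C6A-C5A and C4A-C3A). The four-membered ring opens, a six-electron electrocyclization (C6A-C1A) closes ring A, and tautomerization gives phenol A1.
- For it: the oxygen pattern of ring A is set by the mechanism, with the C6A hydroxyl coming from the ketene carbonyl and the C4A methoxy from the alkyne, so no late ether cleavage is needed. The ester bond to ring B is made on an unhindered open-chain acid before ring A exists. On both points it is stronger than the chosen strategy.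
- Against it: C5A arrives as a silyloxymethyl group, two oxidation levels too low. A1 therefore needs desilylation, two oxidations next to a free electron-rich phenol (an ortho-hydroxybenzyl alcohol, prone to quinone methide chemistry) and removal of the benzyl ether on C6B. A3 is a volatile, acid-sensitive ynol ether that has to be made. A2 combines a diazo group with an electron-poor alkene that can react with it, and its preparation requires ring B to be protected selectively first.
- Comparison: the sequence would be roughly twice as long as the chosen one. The chosen strategy gives up the built-in oxygen differentiation and in return has the correct oxidation level on C5A from the first step, purchased arenes as the only building blocks, and six steps.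

**Alternative 2:** biomimetic ketene capture and aldol folding.
- Disconnection: the ester C-O bond and the C1A-C2A bond of ring A are cut, giving compound 8 and a diketo-dioxinone A5 that carries the benzyl ester branch.
- Forward key step: heating A5 with 8 opens the dioxinone ring by cycloreversion to a ketene function, which the hydroxyl on C4B captures. The resulting open-chain triketo aryl ester closes ring A by aldol condensation (C1A-C2A) and dehydration to give A4.
- For it: the ester forms by addition to a ketene, before the acyl carbon is flanked by ring substituents, without metal or carbon monoxide. On the problem of hindered ester formation it is at least as strong as the chosen strategy. The carboxyl on C5A is also at the right oxidation level.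
- Against it: A5 is a branched polycarbonyl compound with a highly enolised methine between three carbonyls, and is hard to assemble and handle. The open-chain intermediate has competing closures, notably attack of the C3A methylene on the aryl ester carbonyl, which would expel ring B, and O-cyclisation to pyranones. A4 has both the C4A and C6A hydroxyls free, so the C4A oxygen must then be methylated selectively in the presence of three phenols.
- Comparison: the differentiation problem returns in a harder form. The chosen strategy has to distinguish only two ethers, one of which is marked by two flanking carbonyls, and it uses stable aromatic intermediates.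

**Alternative 3:** Diels-Alder benzannulation on the preformed ester.
- Disconnection: C2A-C3A and C1A-C6A are cut, giving the but-2-ynoate ester A8 of ring B and a silyl vinylketene acetal diene A7.
- Forward key step: (4+2) cycloaddition of A7 with A8, elimination of the benzyloxy group from C6A to aromatise, and acidic work-up give A6, which has the same structure as compound 10.
- For it: it is convergent, A8 is one unhindered acylation away from 8, and the ring A oxygens are differentiated by construction. It reaches the structure of 10 without any selective demethylation, and is stronger than the chosen strategy on that point. The step count is similar or slightly lower.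
- Against it: the diene A7 is cross-conjugated, carries an electron-withdrawing ester on the carbon that becomes C5A, and is fully substituted at the ketene acetal terminus that must bond to the alkyne carbon next to the ester. The dienophile A8 has a methyl group on its electrophilic carbon, which makes ynoates sluggish. The chelated hydroxyl on C6B is acidic enough to protonate or desilylate a ketene acetal, so it would need its own protection. Under the heating required, silyl migration or open-chain conjugate addition can replace the cycloaddition.
- Comparison: the whole route would depend on a cycloaddition between two deactivated, hindered partners, and if it fails nothing made up to that point can be reused. In the chosen strategy the key step works on robust arenes, and iodide 6 also feeds a classical ester synthesis if the carbonylation fails.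

Key step: step 4

## Route

**Step 1**
Reactants: 1 3,5-dimethoxytoluene
Product: 3 2,6-dimethoxy-4-methylbenzoic acid, via 2,6-dimethoxy-4-methylphenyllithium 2 (not isolated)
Conditions: n-BuLi, TMEDA, THF, 0 °C to rt; CO2 (dry gas), −78 °C to rt; aq. HCl
Reagents that add atoms: carbon dioxide, O=C=O
Why: Directed ortho-metalation followed by carboxylation; the ring hydrogen between the two methoxy groups is the most acidic and both oxygens coordinate lithium, so deprotonation should occur there, and the hindered aryllithium 2 adds once to CO2.

**Step 2**
Reactants: 3 2,6-dimethoxy-4-methylbenzoic acid; 4 benzyl bromide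
Product: 5 benzyl 2,6-dimethoxy-4-methylbenzoate
Conditions: K2CO3, DMF, rt
Reagents that add atoms: none
Why: SN2 O-alkylation of the carboxylate; the new bond forms at the benzylic carbon of 4, so the two ortho methoxy groups that block acyl-transfer esterification do not interfere.

**Step 3**
Reactants: 5 benzyl 2,6-dimethoxy-4-methylbenzoate
Product: 6 benzyl 3-iodo-2,6-dimethoxy-4-methylbenzoate
Conditions: N-iodosuccinimide (1.05 equiv), CF3CO2H (cat.), MeCN, 0 °C to rt, dark
Reagents that add atoms: N-iodosuccinimide, O=C1CCC(=O)N1I
Why: Electrophilic aromatic iodination; the two free positions are equivalent by symmetry and each is activated ortho and para by the methoxy groups, so one mono-iodide should form, and iodinating the ester (not the acid) avoids ipso-iododecarboxylation.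

**Step 4**
Reactants: 6 benzyl 3-iodo-2,6-dimethoxy-4-methylbenzoate; 7 carbon monoxide; 8 methyl atrarate (methyl 2,4-dihydroxy-3,6-dimethylbenzoate)
Product: 9 methyl 4-{[3-(benzyloxycarbonyl)-2,4-dimethoxy-6-methylbenzoyl]oxy}-2-hydroxy-3,6-dimethylbenzoate
Conditions: Pd(OAc)2 (5 mol %), Xantphos (7.5 mol %), Et3N (3 equiv), CO (5 bar), toluene, 90 °C
Reagents that add atoms: none
Why: Pd(OAc)2 is reduced in the flask to a zerovalent palladium-Xantphos complex, which inserts into the C-I bond of 6; CO (7) then coordinates and the aryl group migrates onto it, a step helped by the two ortho substituents because it moves the metal one atom away from the crowded ring, giving an aroyl complex of divalent palladium. Triethylamine deprotonates the hydroxyl on C4B of 8, the phenoxide replaces iodide on palladium (or attacks the acyl carbon directly), and C-O bond formation releases ester 9 and returns zerovalent palladium, so the C1A-carbonyl bond and the carbonyl-oxygen bond are both made in one turnover. The closest known reaction type is the palladium-catalysed alkoxy- and aryloxycarbonylation of aryl iodides (Heck carbonylation) run with phenols under Pd(OAc)2 and Xantphos, applied here to a di-ortho-substituted iodide and a hindered phenol. No ring is closed and no stereocentre is formed. Site selectivity between the two hydroxyls of 8 comes from the substrate: the C6B hydroxyl is hydrogen-bonded to the C1B ester carbonyl and sits between that ester and the C5B methyl, whereas the C4B hydroxyl is para to the ester, more acidic, and has one free ortho position. Carbonylation should win over direct aryl ether formation because CO insertion into the hindered aryl-palladium bond is fast under CO pressure and the wide bite angle of Xantphos stabilises the acyl complex and promotes the ester-forming elimination. The benzyl and methyl esters are inert under these conditions, and since 6 is a single compound only one regioisomer of 9 can arise.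

**Step 5**
Reactants: 9 methyl 4-{[3-(benzyloxycarbonyl)-2,4-dimethoxy-6-methylbenzoyl]oxy}-2-hydroxy-3,6-dimethylbenzoate
Product: 10 methyl 4-{[3-(benzyloxycarbonyl)-2-hydroxy-4-methoxy-6-methylbenzoyl]oxy}-2-hydroxy-3,6-dimethylbenzoate
Conditions: BCl3 (1 M in CH2Cl2, 2.5 equiv), CH2Cl2, −78 to −20 °C; aq. HCl (1 M), 0 °C
Reagents that add atoms: none
Why: Chelation-controlled Lewis-acid ether cleavage; BCl3 bridges a carbonyl oxygen and the ether oxygen and chloride removes the methyl group by SN2, and the C6A ether should react first because it alone lies between two carbonyl groups and is twisted out of the ring plane by two ortho substituents, which makes its oxygen the more basic. The C4A ether is conjugated with the ring and can use only the C5A ester, which is already engaged after the first cleavage; one equivalent of BCl3 is consumed by the C6B hydroxyl and returned on work-up, and the methyl ester and depside linkage should hold at low temperature.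

**Step 6**
Reactants: 10 methyl 4-{[3-(benzyloxycarbonyl)-2-hydroxy-4-methoxy-6-methylbenzoyl]oxy}-2-hydroxy-3,6-dimethylbenzoate
Product: 11 2-hydroxy-3-{[3-hydroxy-4-(methoxycarbonyl)-2,5-dimethylphenoxy]carbonyl}-6-methoxy-4-methylbenzoic acid
Conditions: H2 (1 atm), 10% Pd/C, EtOAc, rt
Reagents that add atoms: none
Why: Hydrogenolysis of the benzyl ester under neutral conditions; the aryl ester, methyl ester and methyl ether are inert to H2 over Pd/C, and the non-nucleophilic solvent rules out transesterification of the depside.

## Compound list

1 | 3,5-dimethoxytoluene | COc1cc(C)cc(OC)c1 | starting material
2 | 2,6-dimethoxy-4-methylphenyllithium | [Li]c1c(OC)cc(C)cc1OC | intermediate (not isolated)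
3 | 2,6-dimethoxy-4-methylbenzoic acid | COc1cc(C)cc(OC)c1C(=O)O | intermediate
4 | benzyl bromide | BrCc1ccccc1 | starting material
5 | benzyl 2,6-dimethoxy-4-methylbenzoate | COc1cc(C)cc(OC)c1C(=O)OCc1ccccc1 | intermediate
6 | benzyl 3-iodo-2,6-dimethoxy-4-methylbenzoate | COc1cc(C)c(I)c(OC)c1C(=O)OCc1ccccc1 | intermediate
7 | carbon monoxide | [C-]#[O+] | starting material
8 | methyl atrarate (methyl 2,4-dihydroxy-3,6-dimethylbenzoate) | COC(=O)c1c(C)cc(O)c(C)c1O | starting material
9 | methyl 4-{[3-(benzyloxycarbonyl)-2,4-dimethoxy-6-methylbenzoyl]oxy}-2-hydroxy-3,6-dimethylbenzoate | COC(=O)c1c(C)cc(OC(=O)c2c(C)cc(OC)c(C(=O)OCc3ccccc3)c2OC)c(C)c1O | intermediate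
10 | methyl 4-{[3-(benzyloxycarbonyl)-2-hydroxy-4-methoxy-6-methylbenzoyl]oxy}-2-hydroxy-3,6-dimethylbenzoate | COC(=O)c1c(C)cc(OC(=O)c2c(C)cc(OC)c(C(=O)OCc3ccccc3)c2O)c(C)c1O | intermediate
11 | 2-hydroxy-3-{[3-hydroxy-4-(methoxycarbonyl)-2,5-dimethylphenoxy]carbonyl}-6-methoxy-4-methylbenzoic acid | COC(=O)c1c(C)cc(OC(=O)c2c(C)cc(OC)c(C(=O)O)c2O)c(C)c1O | target

## Step count and least certain steps

Total step count: 6. Longest linear sequence: 6 steps (1 to 3 to 5 to 6 to 9 to 10 to 11); compounds 4, 7 and 8 enter as purchased materials.

**Step 4 (key step).** The most likely failure is slow capture of the crowded aroyl-palladium intermediate by the hindered, weakly nucleophilic phenoxide. Reduction of the C-I bond, hydrolysis of the acyl complex by traces of water, or precipitation of palladium metal under CO could then take over. Acylation at the C6B hydroxyl is a smaller concern.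
Fallback, setting out from 6 and coming back at 9: iodine-magnesium exchange with iPrMgCl·LiCl in THF at −20 °C should give [3-(benzyloxycarbonyl)-2,4-dimethoxy-6-methylphenyl]magnesium chloride F1; the hindered benzyl ester tolerates this at low temperature. F1 is carboxylated with CO2 to 3-(benzyloxycarbonyl)-2,4-dimethoxy-6-methylbenzoic acid F2. Trifluoroacetic anhydride in toluene converts F2 into 3-(benzyloxycarbonyl)-2,4-dimethoxy-6-methylbenzoic trifluoroacetic anhydride F3. F3 ionises readily because of the di-ortho substitution and acylates the hydroxyl on C4B of 8, which is the classical depside esterification, to give 9.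

**Step 5.** The most likely failure is incomplete discrimination between the two ethers: the C4A ether is also ortho to the C5A ester and could be cleaved after, or in place of, the C6A ether. Lewis-acid attack on the benzyl ester or the depside linkage is the second concern. Partial loss of the benzyl ester would be harmless, since it leads to 11.
Fallback, setting out from 6 and coming back at 11: the discrimination is moved to the small arene, where isomers can be separated and no depside is present. BCl3 in CH2Cl2 at −78 °C should cleave the ether of 6 that is flanked by iodine and the ester, giving benzyl 2-hydroxy-3-iodo-6-methoxy-4-methylbenzoate F4; the remaining methoxy group is the one next to the ring hydrogen, which allows a simple structural check. Benzylation with 4 and K2CO3 in DMF gives benzyl 2-(benzyloxy)-3-iodo-6-methoxy-4-methylbenzoate F5. Carbonylative coupling of F5 with 7 and 8 under the conditions of step 4 gives methyl 4-{[2-(benzyloxy)-3-(benzyloxycarbonyl)-4-methoxy-6-methylbenzoyl]oxy}-2-hydroxy-3,6-dimethylbenzoate F6. One hydrogenolysis over Pd/C removes both benzyl groups and gives 11, so no Lewis acid touches the depside.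

**Step 6.** The most likely failures are slow hydrogenolysis of a benzyl ester shielded by two ortho oxygen substituents, and decarboxylation of the freed electron-rich salicylic acid if the mixture is warmed or concentrated hot.
Fallback, setting out from 10 and coming back at 11: Lewis-acid debenzylation with BCl3 and pentamethylbenzene as cation scavenger in CH2Cl2 at −78 to 0 °C, followed by cold aqueous work-up. The benzyl group leaves as a cation that the scavenger traps, no hydrogen or metal surface is involved, and no new intermediate is made.

**Step 1.** The most likely failures are incomplete metalation, metalation at the wrong site (the ring position beside the methyl group, or the benzylic methyl), and addition of a second aryllithium to the lithium carboxylate.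
Fallback, setting out from 4 together with purchased 2,6-dihydroxy-4-methylbenzoic acid F7 (which replaces 1) and coming back at 5: selective carboxylate benzylation of F7 with 4 and KHCO3 in DMF near room temperature, kept mild to avoid decarboxylation, gives benzyl 2,6-dihydroxy-4-methylbenzoate F8. Double O-methylation of F8 with iodomethane and K2CO3 in acetone at reflux gives 5 without any organolithium step.

## Further compounds

F1 | step 4 | [3-(benzyloxycarbonyl)-2,4-dimethoxy-6-methylphenyl]magnesium chloride | COc1cc(C)c([Mg]Cl)c(OC)c1C(=O)OCc1ccccc1
F2 | step 4 | 3-(benzyloxycarbonyl)-2,4-dimethoxy-6-methylbenzoic acid | COc1cc(C)c(C(=O)O)c(OC)c1C(=O)OCc1ccccc1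
F3 | step 4 | 3-(benzyloxycarbonyl)-2,4-dimethoxy-6-methylbenzoic trifluoroacetic anhydride | COc1cc(C)c(C(=O)OC(=O)C(F)(F)F)c(OC)c1C(=O)OCc1ccccc1
F4 | step 5 | benzyl 2-hydroxy-3-iodo-6-methoxy-4-methylbenzoate | COc1cc(C)c(I)c(O)c1C(=O)OCc1ccccc1
F5 | step 5 | benzyl 2-(benzyloxy)-3-iodo-6-methoxy-4-methylbenzoate | COc1cc(C)c(I)c(OCc2ccccc2)c1C(=O)OCc1ccccc1
F6 | step 5 | methyl 4-{[2-(benzyloxy)-3-(benzyloxycarbonyl)-4-methoxy-6-methylbenzoyl]oxy}-2-hydroxy-3,6-dimethylbenzoate | COC(=O)c1c(C)cc(OC(=O)c2c(C)cc(OC)c(C(=O)OCc3ccccc3)c2OCc4ccccc4)c(C)c1O
F0 | step 6 | none | none
F7 | step 1 | 2,6-dihydroxy-4-methylbenzoic acid | Cc1cc(O)c(C(=O)O)c(O)c1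
F8 | step 1 | benzyl 2,6-dihydroxy-4-methylbenzoate | Cc1cc(O)c(C(=O)OCc2ccccc2)c(O)c1
A1 | alternative 1 | methyl 2-(benzyloxy)-4-{[3-(tert-butyldimethylsilyloxymethyl)-2-hydroxy-4-methoxy-6-methylbenzoyl]oxy}-3,6-dimethylbenzoate | COC(=O)c1c(C)cc(OC(=O)c2c(C)cc(OC)c(CO[Si](C)(C)C(C)(C)C)c2O)c(C)c1OCc1ccccc1
A2 | alternative 1 | 3-(benzyloxy)-4-(methoxycarbonyl)-2,5-dimethylphenyl (E)-5-diazo-3-methyl-4-oxopent-2-enoate | COC(=O)c1c(C)cc(OC(=O)/C=C(\C)C(=O)C=[N+]=[N-])c(C)c1OCc1ccccc1
A3 | alternative 1 | tert-butyl[(3-methoxyprop-2-yn-1-yl)oxy]dimethylsilane | COC#CCO[Si](C)(C)C(C)(C)C
A4 | alternative 2 | methyl 4-{[3-(benzyloxycarbonyl)-2,4-dihydroxy-6-methylbenzoyl]oxy}-2-hydroxy-3,6-dimethylbenzoate | COC(=O)c1c(C)cc(OC(=O)c2c(C)cc(O)c(C(=O)OCc3ccccc3)c2O)c(C)c1O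
A5 | alternative 2 | benzyl 2-(2,2-dimethyl-4-oxo-4H-1,3-dioxin-6-yl)-3,5-dioxohexanoate | CC(=O)CC(=O)C(C(=O)OCc1ccccc1)C1=CC(=O)OC(C)(C)O1
A6 | alternative 3 | methyl 4-{[3-(benzyloxycarbonyl)-2-hydroxy-4-methoxy-6-methylbenzoyl]oxy}-2-hydroxy-3,6-dimethylbenzoate (same structure as 10) | COC(=O)c1c(C)cc(OC(=O)c2c(C)cc(OC)c(C(=O)OCc3ccccc3)c2O)c(C)c1O
A7 | alternative 3 | benzyl 2-[(benzyloxy)(trimethylsilyloxy)methylidene]-3-methoxybut-3-enoate (ketene acetal geometry not defined) | C=C(OC)C(C(=O)OCc1ccccc1)=C(OCc1ccccc1)O[Si](C)(C)C
A8 | alternative 3 | methyl 4-(but-2-ynoyloxy)-2-hydroxy-3,6-dimethylbenzoate | COC(=O)c1c(C)cc(OC(=O)C#CC)c(C)c1O
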